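**Retrosynthetic overview**
1. Target ⇒ lactonisation and redox adjustment of keto aldehyde 28 ⇒ key step: intermolecular Michael addition of the C8 aldehyde enolate of 26 to isopropyl vinyl ketone 27 (C7–C8 bond, C8 quaternary centre).
2. 26 ⇒ one-carbon homologation of bridged amino ketone 24 ⇒ tricyclic ketone 22 + MeNH2 + 2 CH2O (double Mannich: piperidine ring, C15 quaternary centre).
3. 22 ⇒ ring-closing metathesis of 17 (seven-membered ring) ⇒ enol triflate/Stille allylation at C23 and vinyl Grignard addition at C8.
4. C8/C11 are told apart by transannular epoxide opening and Baeyer–Villiger oxidation on the Diels–Alder adduct 3 of cyclopentadiene and cyclopentenone (sets C13, C15, C26, C27 all-cis); O28 comes from a Rubottom oxidation.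
5. Ring order: cyclopentane A + cyclopentane B (Diels–Alder) → cycloheptane (metathesis) → piperidine (Mannich) → lactone.

Atom labels: the heavy atoms of the target are numbered 1–28 in the order of its SMILES (C4 side-chain ketone, C8 quaternary carbon, C9 OCH2, C11 lactone C=O, C13/C15/C20/C26/C27 other stereocentres, N17, C23=C24 alkene, O28 tertiary OH); the same labels are used for all intermediates.
Assumption: the (S)-oxazaborolidine of step 1 is taken to give the drawn enantiomer of 3; if it gives the antipode, the (R)-catalyst is used.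
Note: centres left undefined in a SMILES (C8 in 11–20 and 26, C20 in 23, C4 in 29–30) are epimer mixtures that are removed later.

**Steps**

Step 1
Reactants: 1 cyclopenta-1,3-diene; 2 cyclopent-2-en-1-one
Product: 3 endo-tricyclo[5.2.1.0(2,6)]dec-8-en-3-one (C23 ketone and C8=C11 alkene)
Conditions: (S)-1-(2-methylphenyl)-3,3-diphenyltetrahydropyrrolo[1,2-c][1,3,2]oxazaborole (20 mol%), Tf2NH (20 mol%), CH2Cl2, −78 → −40 °C
Reagents that add atoms: none
Why: Catalytic enantioselective Diels–Alder reaction in which the protonated oxazaborolidine binds the enone and blocks one face while the endo transition state puts the cyclopentanone ring under the new C8=C11 bridge, so C13, C15, C26 and C27 are set all-cis in one step.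

Step 2
Reactants: 3 endo-tricyclodecenone
Product: 4 triethylsilyl enol ether C23(OSiEt3)=C27
Conditions: Et3SiCl, Et3N, DMF, 110 °C
Reagents that add atoms: chlorotriethylsilane CC[Si](Cl)(CC)CC
Why: Equilibrating (thermodynamic) enol silylation gives the more substituted ring-fusion enol ether, the only regiochemistry that allows oxygenation of C27.

Step 3
Reactants: 4 triethylsilyl enol ether
Product: 6 exo-epoxy C27-silyloxy ketone, via silyloxy ketone 5 (not isolated)
Conditions: mCPBA (2.3 equiv), NaHCO3, CH2Cl2, −20 → 20 °C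
Reagents that add atoms: mCPBA OOC(=O)c1cccc(Cl)c1
Why: Rubottom oxidation in which the peracid attacks the enol ether from the open exo face and a 1,4-silyl shift gives the C27 silyloxy ketone with O28 cis to H26 (the cis ring fusion is kept), after which the second equivalent epoxidises the strained norbornene from its exo face (Prilezhaev epoxidation).

Step 4
Reactants: 6 exo-epoxy C27-silyloxy ketone
Product: 8 cage ether alcohol (C23–O–C8 bridge and exo C11–OH), via endo alcohol 7 (not isolated)
Conditions: NaBH4, MeOH, 0 °C; then 40 °C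
Reagents that add atoms: none
Why: Hydride adds to the ketone from the convex exo face and the resulting endo C23 alkoxide opens the exo epoxide at the nearer carbon C8 in a 5-exo SN2 reaction (inversion at C8), so C8 becomes an ether carbon and C11 a free alcohol and the two former alkene carbons are told apart.

Step 5
Reactants: 8 cage ether alcohol
Product: 9 cage ether C11 ketone
Conditions: Dess–Martin periodinane, NaHCO3, CH2Cl2, 20 °C
Reagents that add atoms: none
Why: Dess–Martin oxidation of the only free (secondary) alcohol gives the C11 ketone without touching the silyl ether.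

Step 6
Reactants: 9 cage ether C11 ketone
Product: 10 lactone acetal C11(=O)–O–C8H–O–C23
Conditions: mCPBA, NaHCO3, CH2Cl2, 0 → 20 °C
Reagents that add atoms: mCPBA OOC(=O)c1cccc(Cl)c1
Why: Baeyer–Villiger oxidation of the strained norbornanone in which the α-alkoxy carbon C8 migrates (much higher migratory aptitude than bridgehead C13, retention at C8), which makes C11 a carboxyl carbon and C8 an acetal carbon.

Step 7
Reactants: 10 lactone acetal
Product: 11 lactol acid (C13–CO2H and C8 lactol on O23)
Conditions: LiOH, THF–H2O, 0 → 20 °C; then 1 M HCl to pH 4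
Reagents that add atoms: water O
Why: Saponification of the acyloxy acetal frees the C11 acid and leaves C8 as a lactol, so C8 is at the aldehyde level and C11 at the acid level.

Step 8
Reactants: 11 lactol acid
Product: 12 C8 vinyl carbinol hydroxy acid
Conditions: CH2=CHMgBr (5 equiv), THF, −78 → 0 °C; aq NH4Cl
Reagents that add atoms: vinylmagnesium bromide C=C[Mg]Br
Why: Grignard addition to the open hydroxy aldehyde form of the lactol while the acid is masked as its unreactive carboxylate gives the C8 vinyl carbinol (C8 epimers, removed by the later oxidation).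

Step 9
Reactants: 12 C8 vinyl carbinol hydroxy acid
Product: 13 methyl ester diol
Conditions: Me3SiCHN2, toluene–MeOH, 0 °C
Reagents that add atoms: (trimethylsilyl)diazomethane C[Si](C)(C)C=[N+]=[N-]
Why: Esterification with the diazoalkane under neutral conditions avoids lactonisation of the hydroxy acid.

Step 10
Reactants: 13 methyl ester diol
Product: 14 C8 tert-butyldimethylsilyl ether
Conditions: tBuMe2SiCl, imidazole, DMF, 0 °C
Reagents that add atoms: tert-butyldimethylsilyl chloride CC(C)(C)[Si](C)(C)Cl
Why: Selective silylation of the less hindered allylic C8–OH, because the C23–OH sits on the concave face next to the quaternary C27–OSiEt3 and stays free.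

Step 11
Reactants: 14 C8 silyl ether
Product: 15 C23 ketone
Conditions: Dess–Martin periodinane, NaHCO3, CH2Cl2, 20 °C
Reagents that add atoms: none
Why: Dess–Martin oxidation of the remaining secondary alcohol restores the C23 ketone.

Step 12
Reactants: 15 C23 ketone
Product: 16 enol triflate C23(OTf)=C24
Conditions: KN(SiMe3)2, THF, −78 °C; PhNTf2, −78 → 0 °C; aq NH4Cl
Reagents that add atoms: N-phenylbis(trifluoromethanesulfonimide) FC(F)(F)S(=O)(=O)N(c1ccccc1)S(=O)(=O)C(F)(F)F
Why: Kinetic enolisation can only go toward C24 (C27 is quaternary) and O-triflation fixes the future C23=C24 double bond.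

Step 13
Reactants: 16 enol triflate
Product: 17 C23-allyl cyclopentene
Conditions: allylSnBu3, Pd(PPh3)4 (5 mol%), LiCl (3 equiv), THF, 65 °C
Reagents that add atoms: allyltributylstannane C=CC[Sn](CCCC)(CCCC)CCCC
Why: Stille cross-coupling (zerovalent palladium) of the enol triflate attaches C22 and C21 to C23 with the C23=C24 alkene already in place.

Step 14
Reactants: 17 C23-allyl cyclopentene
Product: 18 tricyclic cycloheptene (C20=C21)
Conditions: second-generation Grubbs catalyst (5 mol%), CH2Cl2 (2 mM), 40 °C
Reagents that add atoms: none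
Why: Ring-closing olefin metathesis between the C8 vinyl and C23 allyl groups, both on the concave face of ring A, closes the cis-fused seven-membered ring while the trisubstituted C23=C24 alkene is inert.

Step 15
Reactants: 18 tricyclic cycloheptene
Product: 19 diol (C8–OH and C27–OH)
Conditions: HF·pyridine, pyridine, THF, 0 → 20 °C
Reagents that add atoms: none
Why: Fluoride desilylation under non-basic conditions frees both alcohols without lactonisation or elimination.

Step 16
Reactants: 19 diol
Product: 20 dihydro diol
Conditions: H2 (1 atm), RhCl(PPh3)3 (10 mol%), benzene, 20 °C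
Reagents that add atoms: none
Why: Homogeneous hydrogenation with Wilkinson's catalyst reduces the cis-disubstituted C20=C21 alkene much faster than the hindered trisubstituted C23=C24 alkene and does not cleave the allylic alcohol.

Step 17
Reactants: 20 dihydro diol
Product: 21 tricyclic β-hydroxy ketone (C8 ketone)
Conditions: Dess–Martin periodinane, NaHCO3, CH2Cl2, 20 °C
Reagents that add atoms: none
Why: Dess–Martin oxidation of the secondary C8 alcohol gives the ketone while the tertiary C27 alcohol is inert.

Step 18
Reactants: 21 tricyclic β-hydroxy ketone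
Product: 22 O28 methoxymethyl ether
Conditions: MeOCH2Cl, iPr2NEt, Bu4NI (cat.), CH2Cl2, 40 °C
Reagents that add atoms: chloromethyl methyl ether COCCl
Why: Methoxymethyl ether formation protects the tertiary allylic alcohol against retro-aldol cleavage and ionisation in the next steps and is small enough not to block C15.

Step 19
Reactants: 22 O28 methoxymethyl ether
Product: 24 bridged N-methyl amino ketone, via mono-Mannich base 23 (not isolated)
Conditions: MeNH2·HCl, (CH2O)n, AcOH, MeOH, 65 °C; NaHCO3 work-up
Reagents that add atoms: methylamine hydrochloride CN.Cl; formaldehyde C=O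
Why: Double Mannich reaction in which aminomethylation at the C20 methylene is followed by intramolecular Mannich closure of the N-methyl iminium ion onto the C15 enol from the convex face (cis to H26 and O28, the other face carries the seven-membered ring), which creates the piperidine ring, the C15 quaternary centre and the C20 bridgehead fixed by the bicycle.

Step 20
Reactants: 24 bridged N-methyl amino ketone
Product: 26 C8 aldehyde, via methyl enol ether 25 (not isolated)
Conditions: MeOCH2PPh3Cl, KN(SiMe3)2, THF, 0 → 50 °C; then 1 M HCl, THF, 20 °C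
Reagents that add atoms: (methoxymethyl)triphenylphosphonium chloride COC[P+](c1ccccc1)(c1ccccc1)c1ccccc1.[Cl-]; water O
Why: Wittig methoxymethylenation of the bridge ketone followed by enol ether hydrolysis is the standard one-carbon homologation to the aldehyde (C8 epimers, both give the same enolate).

Step 21
Reactants: 26 C8 aldehyde; 27 4-methylpent-1-en-3-one (isopropyl vinyl ketone)
Product: 28 keto aldehyde with C8 quaternary
Conditions: KN(SiMe3)2 (1.05 equiv), THF, −78 °C; 27 (1.5 equiv), −78 → −20 °C; AcOH quench
Reagents that add atoms: none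
Why: Intermolecular Michael addition of the aldehyde enolate to the vinyl ketone joins the two fragments and creates the C8 quaternary centre, the electrophile entering from the open piperidine side because the other face lies in the concave pocket under ring A, so the formyl carbon C9 ends up next to the C13 ester.

Step 22
Reactants: 28 keto aldehyde
Product: 29 diol ester (C9–OH and C4–OH)
Conditions: NaBH4 (excess), MeOH, 0 → 20 °C
Reagents that add atoms: none
Why: Borohydride reduction of both the hindered aldehyde and the side-chain ketone avoids a chemoselectivity problem (C4 epimers, removed in step 24).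

Step 23
Reactants: 29 diol ester
Product: 30 seven-membered lactone alcohol
Conditions: DBU (2 equiv), toluene, 100 °C
Reagents that add atoms: none
Why: Base-mediated intramolecular transesterification (lactonisation) of the primary C9 alcohol with the cis C13 ester closes the lactone, and any C13 epimer converges because only the cis ester can cyclise.

Step 24
Reactants: 30 lactone alcohol
Product: 31 O28 methoxymethyl ether of the target
Conditions: Dess–Martin periodinane, NaHCO3, CH2Cl2, 20 °C
Reagents that add atoms: none
Why: Dess–Martin oxidation of the secondary C4 alcohol restores the isopropyl ketone.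

Step 25
Reactants: 31 O28 methoxymethyl ether of the target
Product: 32 target CNP0242289.1
Conditions: ZnBr2, n-PrSH, CH2Cl2, 0 → 20 °C
Reagents that add atoms: none
Why: Lewis acid/thiol cleavage of the methoxymethyl ether (the oxocarbenium fragment is trapped by the thiol) frees the tertiary alcohol without ionising the allylic C27–O bond or opening the lactone.

**Compound list**
1 | cyclopenta-1,3-diene (cracked from commercial dicyclopentadiene) | C1C=CC=C1 | starting material
2 | cyclopent-2-en-1-one | O=C1CCC=C1 | starting material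
3 | endo-tricyclo[5.2.1.0(2,6)]dec-8-en-3-one, all-cis at C13/C15/C26/C27 | O=C1CC[C@H]2[C@@H]1[C@H]1C=C[C@@H]2C1 | intermediate
4 | triethylsilyl enol ether C23(OSiEt3)=C27 of 3 | CC[Si](CC)(CC)OC1CC[C@H]2C=1[C@H]1C=C[C@@H]2C1 | intermediate
5 | C27-(triethylsilyloxy) ketone, exo O28, alkene intact | O=C1CC[C@H]2[C@]1(O[Si](CC)(CC)CC)[C@H]1C=C[C@@H]2C1 | intermediate
6 | exo-C8,C11-epoxide of 5 | O=C1CC[C@H]2[C@]1(O[Si](CC)(CC)CC)[C@H]1[C@@H]3O[C@@H]3[C@@H]2C1 | intermediate
7 | endo C23 alcohol of 6 | O[C@@H]1CC[C@H]2[C@]1(O[Si](CC)(CC)CC)[C@H]1[C@@H]3O[C@@H]3[C@@H]2C1 | intermediate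
8 | cage ether alcohol: C23–O–C8 tetrahydrofuran bridge, exo C11–OH, C27–OSiEt3 | O3[C@@H]1CC[C@H]2[C@]1(O[Si](CC)(CC)CC)[C@H]1[C@@H]3[C@H](O)[C@@H]2C1 | intermediate
9 | cage ether C11 ketone | O3[C@@H]1CC[C@H]2[C@]1(O[Si](CC)(CC)CC)[C@H]1[C@@H]3C(=O)[C@@H]2C1 | intermediate
10 | lactone acetal C11(=O)–O–C8H(–O–C23) | O3[C@@H]1CC[C@H]2[C@]1(O[Si](CC)(CC)CC)[C@H]1[C@@H]3OC(=O)[C@@H]2C1 | intermediate
11 | lactol acid: C13–CO2H, C8 lactol on O23 (anomers) | O3[C@@H]1CC[C@H]2[C@]1(O[Si](CC)(CC)CC)[C@@H](C3O)C[C@H]2C(=O)O | intermediate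
12 | hydroxy acid: C8 vinyl carbinol, endo C23–OH, C13–CO2H | O[C@@H]1CC[C@H]2[C@]1(O[Si](CC)(CC)CC)[C@@H](C(O)C=C)C[C@H]2C(=O)O | intermediate
13 | methyl ester of 12 | O[C@@H]1CC[C@H]2[C@]1(O[Si](CC)(CC)CC)[C@@H](C(O)C=C)C[C@H]2C(=O)OC | intermediate
14 | C8–O-tert-butyldimethylsilyl ether of 13 | O[C@@H]1CC[C@H]2[C@]1(O[Si](CC)(CC)CC)[C@@H](C(O[Si](C)(C)C(C)(C)C)C=C)C[C@H]2C(=O)OC | intermediate
15 | C23 ketone of 14 | O=C1CC[C@H]2[C@]1(O[Si](CC)(CC)CC)[C@@H](C(O[Si](C)(C)C(C)(C)C)C=C)C[C@H]2C(=O)OC | intermediate
16 | enol triflate C23(OTf)=C24 | FC(F)(F)S(=O)(=O)OC1=CC[C@H]2[C@]1(O[Si](CC)(CC)CC)[C@@H](C(O[Si](C)(C)C(C)(C)C)C=C)C[C@H]2C(=O)OC | intermediate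
17 | C23-allyl cyclopentene with C8 vinyl carbinol silyl ether | C=CCC1=CC[C@H]2[C@]1(O[Si](CC)(CC)CC)[C@@H](C(O[Si](C)(C)C(C)(C)C)C=C)C[C@H]2C(=O)OC | intermediate
18 | tricyclic cycloheptene (C20=C21), C8–OSi, C27–OSiEt3, C13–CO2Me | CC(C)(C)[Si](C)(C)OC3C=CCC1=CC[C@H]2[C@]1(O[Si](CC)(CC)CC)[C@@H]3C[C@H]2C(=O)OC | intermediate
19 | diol: C8–OH, C27–OH, C20=C21 and C23=C24 alkenes | OC3C=CCC1=CC[C@H]2[C@]1(O)[C@@H]3C[C@H]2C(=O)OC | intermediate
20 | dihydro diol (C20–C21 saturated) | OC3CCCC1=CC[C@H]2[C@]1(O)[C@@H]3C[C@H]2C(=O)OC | intermediate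
21 | tricyclic β-hydroxy ketone: C8 ketone, C27–OH, C23=C24, C13–CO2Me, H15 cis to O28 | O=C3CCCC1=CC[C@H]2[C@]1(O)[C@@H]3C[C@H]2C(=O)OC | intermediate
22 | O28 methoxymethyl ether of 21 | O=C3CCCC1=CC[C@H]2[C@]1(OCOC)[C@@H]3C[C@H]2C(=O)OC | intermediate
23 | mono-Mannich base: C20–CH2NHMe ketone | O=C3C(CNC)CCC1=CC[C@H]2[C@]1(OCOC)[C@@H]3C[C@H]2C(=O)OC | intermediate
24 | bridged amino ketone: N-methylpiperidine (N17, C16, C15, C8, C20, C19), C8 ketone | COC(=O)[C@@H]3C[C@]14CN(C)C[C@H](C1=O)CCC1=CC[C@H]3[C@@]14OCOC | intermediate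
25 | methyl enol ether C8=C9H–OMe | COC(=O)[C@@H]3C[C@]14CN(C)C[C@H](C1=COC)CCC1=CC[C@H]3[C@@]14OCOC | intermediate
26 | C8 aldehyde (C8–H, C9 formyl) | COC(=O)[C@@H]3C[C@]14CN(C)C[C@H](C1C=O)CCC1=CC[C@H]3[C@@]14OCOC | intermediate
27 | 4-methylpent-1-en-3-one (isopropyl vinyl ketone) | CC(C)C(=O)C=C | starting material
28 | keto aldehyde: C8 quaternary with formyl (C9) and 5-methyl-4-oxohexyl-type side chain (C7–C1) | COC(=O)[C@@H]3C[C@]14CN(C)C[C@H]([C@]1(C=O)CCC(=O)C(C)C)CCC1=CC[C@H]3[C@@]14OCOC | intermediate
29 | diol ester: C9–OH, C4–OH, C13–CO2Me | COC(=O)[C@@H]3C[C@]14CN(C)C[C@H]([C@]1(CO)CCC(O)C(C)C)CCC1=CC[C@H]3[C@@]14OCOC | intermediate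
30 | lactone alcohol: C4–OH, O28 methoxymethyl ether | CC(C)C(O)CC[C@]12COC(=O)[C@@H]3C[C@]14CN(C)C[C@H]2CCC1=CC[C@H]3[C@@]14OCOC | intermediate
31 | O28 methoxymethyl ether of the target | CC(C)C(=O)CC[C@]12COC(=O)[C@@H]3C[C@]14CN(C)C[C@H]2CCC1=CC[C@H]3[C@@]14OCOC | intermediate
32 | CNP0242289.1 | CC(C)C(=O)CC[C@]12COC(=O)[C@@H]3C[C@]14CN(C)C[C@H]2CCC1=CC[C@H]3[C@@]14O | target

**Totals and risks**
Total step count: 25. Longest linear sequence: 25 steps (1 + 2 → 32).

Most likely to fail, first: step 1, because a simple cyclopentenone is a weak dienophile and the enantioselectivity is not assured. The fallback sets out from 1 and comes back at 3. Compound 1 is left to dimerise at 20 °C to endo-dicyclopentadiene F1. SeO2 with KH2PO4 in dioxane–H2O at 90 °C oxidises the allylic CH2 to the racemic convex-face dienol F2. Pseudomonas cepacia lipase with vinyl acetate acylates the unwanted enantiomer and leaves the resolved dienol F3. MnO2 in CH2Cl2 gives the tricyclic dienone F4. Conjugate reduction with [(Ph3P)CuH]6 in wet toluene saturates only the enone double bond and gives 3, so resolution replaces asymmetric catalysis.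

Second: step 19, because the one-pot double Mannich reaction must form the C15 quaternary centre next to the fully substituted C27. The fallback sets out from 22 and comes back at 24. LiN(iPr)2 in THF at −78 °C deprotonates the C20 methylene and CH2=NMe2+ I− gives the dimethylaminomethyl ketone F5. MeI and then NaHCO3 eliminate trimethylamine to give the exo-methylene ketone F6. Aza-Michael addition of MeNH2 in THF at 0 °C gives 23, now isolated. (CH2O)n with CF3CO2H in MeCN at 60 °C closes the piperidine by intramolecular Mannich reaction to 24.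

Third: step 21, because the enolate is hindered and the facial selectivity at C8 rests on a steric argument. The fallback sets out from 26 and comes back at 31. LiOH in THF–H2O gives the aldehyde acid F7. Ac2O with NaOAc at 90 °C cyclodehydrates it to the seven-membered enol lactone F8 (C8=C9–O–C11). Fe(acac)3 (iron tris(acetylacetonate)), PhSiH3 and 27 in EtOH at 60 °C then effect a hydrogen-atom-transfer radical conjugate addition (Giese reaction) at C8. The lactone tether holds C9 under ring A, so the side chain can only enter from the open face, and 31 is formed directly.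

**Further compounds**
F1 | step 1 | endo-dicyclopentadiene (racemic) | C1C=CC2C1C1C=CC2C1
F2 | step 1 | racemic endo-tricyclo[5.2.1.0(2,6)]deca-4,8-dien-3-ol (convex-face OH) | OC1C=CC2C1C1C=CC2C1
F3 | step 1 | resolved dienol of the needed configuration | O[C@H]1C=C[C@H]2[C@@H]1[C@H]1C=C[C@@H]2C1
F4 | step 1 | endo-tricyclo[5.2.1.0(2,6)]deca-4,8-dien-3-one, single enantiomer | O=C1C=C[C@H]2[C@@H]1[C@H]1C=C[C@@H]2C1
F5 | step 19 | C20-(dimethylaminomethyl) ketone | O=C3C(CN(C)C)CCC1=CC[C@H]2[C@]1(OCOC)[C@@H]3C[C@H]2C(=O)OC
F6 | step 19 | C20 exo-methylene ketone | O=C3C(=C)CCC1=CC[C@H]2[C@]1(OCOC)[C@@H]3C[C@H]2C(=O)OC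
F7 | step 21 | aldehyde acid (C13–CO2H, C8–CHO) | OC(=O)[C@@H]3C[C@]14CN(C)C[C@H](C1C=O)CCC1=CC[C@H]3[C@@]14OCOC
F8 | step 21 | bridged enol lactone C8=C9H–O–C11(=O) | C12=COC(=O)[C@@H]3C[C@]14CN(C)C[C@H]2CCC1=CC[C@H]3[C@@]14OCOC
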